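**Assumption:** (2R,3R)-fustin and (+)-gallocatechin are bought as single enantiomers (natural-product suppliers). They supply four of the five stereocentres.

## Retrosynthetic overview
1. Global hydrogenolysis (8 × OBn and the C8–Br) and 3-O-deacetylation lead back to a fully protected, 8-bromo-capped dimer.
2. Key disconnection: the C4(upper)–C6(lower) interflavan bond, made by Friedel–Crafts alkylation of a flavan-4-yl cation.
3. Regiocontrol comes from a bromine cap at C8 of the gallocatechin unit. Control of the 4α configuration comes from participation of the 3-OAc group.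
4. The electrophile is fustin after C4=O reduction, O-benzylation and 3,4-diacetylation. The nucleophile is gallocatechin after O-benzylation and bromination with NBS.
5. No ring is built. Both chroman heterocycles come intact from the chiral pool, and only C4 is newly set.

## Route

**Step 1**
Reactants: 1 (2R,3R)-fustin
Product: 2 (+)-mollisacacidin, (2R,3S,4R)-2,3-trans-3,4-trans-flavan-3,4,7,3',4'-pentaol
Conditions: NaBH4 (excess), EtOH, N2, 0 °C to rt; then H2O, EtOAc extraction at pH 6–7
Reagents that add atoms: none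
Why: In this carbonyl hydride reduction, axial hydride delivery to the half-chair trans-dihydroflavonol gives the equatorial 4-OH (3,4-trans), and C4 is ionised again in step 6 so any 4-epimer is harmless.

**Step 2**
Reactants: 2 (+)-mollisacacidin
Product: 3 7,3',4'-tri-O-benzylmollisacacidin (2R,3S,4R)
Conditions: BnBr (3.3 equiv), K2CO3, DMF, Ar, 0 °C to rt
Reagents that add atoms: benzyl bromide, BrCc1ccccc1
Why: In this Williamson ether synthesis K2CO3 deprotonates only the three phenols, so the 3,4-diol and all stereocentres are untouched.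

**Step 3**
Reactants: 3 7,3',4'-tri-O-benzylmollisacacidin
Product: 4 3,4-di-O-acetyl-7,3',4'-tri-O-benzylmollisacacidin (2R,3R,4R)
Conditions: Ac2O, pyridine, DMAP (cat.), rt
Reagents that add atoms: acetic anhydride, CC(=O)OC(C)=O
Why: One O-acylation installs both the C4 leaving group and the participating 3-OAc group without breaking any C–O bond at a stereocentre.

**Step 4**
Reactants: 5 (+)-gallocatechin (2R,3S)
Product: 6 5,7,3',4',5'-penta-O-benzylgallocatechin (2R,3S)
Conditions: BnBr (5.5 equiv), K2CO3, degassed DMF, Ar, 0 °C to rt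
Reagents that add atoms: benzyl bromide, BrCc1ccccc1
Why: This Williamson ether synthesis is selective for phenols over the secondary 3-OH, and strict exclusion of air protects the pyrogallol ring.

**Step 5**
Reactants: 6 5,7,3',4',5'-penta-O-benzylgallocatechin
Product: 7 8-bromo-5,7,3',4',5'-penta-O-benzylgallocatechin (2R,3S)
Conditions: NBS (1.0 equiv), CH2Cl2, −78 °C to 0 °C
Reagents that add atoms: N-bromosuccinimide, O=C1CCC(=O)N1Br
Why: Electrophilic aromatic bromination of O-alkylated flavan-3-ols goes to C8 of the phloroglucinol A-ring, the most nucleophilic and least hindered site, and so caps the position that would otherwise give the 4→8 dimer.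

**Step 6**
Reactants: 4 3,4-di-O-acetyl-7,3',4'-tri-O-benzylmollisacacidin (1 equiv); 7 8-bromo-penta-O-benzylgallocatechin (2–3 equiv, excess recovered)
Product: 9 3-O-acetyl octa-O-benzyl 8-bromo (4α,6) dimer, via 3,4-cis-fused acetoxonium ion 8 (not isolated)
Conditions: TMSOTf (0.2 equiv), 4 Å MS, CH2Cl2, −40 °C to 0 °C; then aq NaHCO3
Reagents that add atoms: none
Why: In this Lewis-acid Friedel–Crafts alkylation the 4-OAc ionises to a 2,4-dioxygenated benzylic cation that the β-3-OAc captures (neighbouring-group participation), so the only free A-ring carbon of 7 (C6) attacks from the α-face and gives the 3,4-trans (4α) bond, while the resorcinol-type A-ring of 4 is too weak a nucleophile to self-condense.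

**Step 7**
Reactants: 9 acetylated bromo dimer
Product: 10 octa-O-benzyl 8-bromo (4α,6) dimer
Conditions: NaOMe (cat.), MeOH/THF, rt to 40 °C
Reagents that add atoms: none
Why: Zemplén-type transesterification cleaves the acyl–oxygen bond only, so C3 keeps its configuration and the benzyl ethers and aryl bromide are inert.

**Step 8**
Reactants: 10 octa-O-benzyl bromo dimer
Product: 11 target
Conditions: H2 (1 atm), 20% Pd(OH)2/C, THF/MeOH/H2O, rt; filter under Ar, Sephadex LH-20, lyophilise
Reagents that add atoms: none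
Why: Catalytic hydrogenolysis removes all eight benzyl ethers and hydrodebrominates C8 in one operation, and the 5-deoxy (profisetinidin) interflavan bond tolerates the one equivalent of dilute HBr formed.

## Compound list
1 | (2R,3R)-fustin | Oc1ccc2c(c1)O[C@H](c1ccc(O)c(O)c1)[C@@H](O)C2=O | starting material
2 | (+)-mollisacacidin (2R,3S,4R) | Oc1ccc2c(c1)O[C@H](c1ccc(O)c(O)c1)[C@@H](O)[C@@H]2O | intermediate
3 | 7,3',4'-tri-O-benzylmollisacacidin | O(Cc1ccccc1)c1ccc2c(c1)O[C@H](c1ccc(OCc3ccccc3)c(OCc3ccccc3)c1)[C@@H](O)[C@@H]2O | intermediate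
4 | 3,4-di-O-acetyl-7,3',4'-tri-O-benzylmollisacacidin | O(Cc1ccccc1)c1ccc2c(c1)O[C@H](c1ccc(OCc3ccccc3)c(OCc3ccccc3)c1)[C@@H](OC(C)=O)[C@@H]2OC(C)=O | intermediate
5 | (+)-gallocatechin (2R,3S) | Oc1cc(O)c2C[C@H](O)[C@@H](c3cc(O)c(O)c(O)c3)Oc2c1 | starting material
6 | 5,7,3',4',5'-penta-O-benzylgallocatechin | O(Cc1ccccc1)c1cc(OCc3ccccc3)c2C[C@H](O)[C@@H](c3cc(OCc4ccccc4)c(OCc4ccccc4)c(OCc4ccccc4)c3)Oc2c1 | intermediate
7 | 8-bromo-5,7,3',4',5'-penta-O-benzylgallocatechin | O(Cc1ccccc1)c1cc(OCc3ccccc3)c2C[C@H](O)[C@@H](c3cc(OCc4ccccc4)c(OCc4ccccc4)c(OCc4ccccc4)c3)Oc2c1Br | intermediate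
8 | 3,4-cis-fused (β-face) 2-methyl-1,3-dioxolan-2-ylium (acetoxonium) ion of the tri-O-benzylfisetinidol unit | O(Cc1ccccc1)c1ccc2c(c1)O[C@H](c1ccc(OCc4ccccc4)c(OCc4ccccc4)c1)[C@H]3OC(C)=[O+][C@H]32 | intermediate (not isolated)
9 | 3-O-acetyl octa-O-benzyl 8-bromo (4α,6) dimer | O(Cc1ccccc1)c1ccc2c(c1)O[C@H](c1ccc(OCc3ccccc3)c(OCc3ccccc3)c1)[C@@H](OC(C)=O)[C@@H]2c1c(OCc3ccccc3)c(Br)c2c(c1OCc3ccccc3)C[C@H](O)[C@@H](c1cc(OCc3ccccc3)c(OCc3ccccc3)c(OCc3ccccc3)c1)O2 | intermediate
10 | octa-O-benzyl 8-bromo (4α,6) dimer | O(Cc1ccccc1)c1ccc2c(c1)O[C@H](c1ccc(OCc3ccccc3)c(OCc3ccccc3)c1)[C@@H](O)[C@@H]2c1c(OCc3ccccc3)c(Br)c2c(c1OCc3ccccc3)C[C@H](O)[C@@H](c1cc(OCc3ccccc3)c(OCc3ccccc3)c(OCc3ccccc3)c1)O2 | intermediate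
11 | target | Oc1ccc2c(c1)O[C@H](c1ccc(O)c(O)c1)[C@@H](O)[C@@H]2c1c(O)cc2c(c1O)C[C@H](O)[C@@H](c1cc(O)c(O)c(O)c1)O2 | target

## Summary
Total steps: 8. Longest linear sequence: 6 (steps 1, 2, 3, 6, 7, 8).

**Three steps most likely to fail**

**Step 6.** C6 of 7 is flanked by two OBn groups and deactivated by bromine, so coupling may be slow or may stop at O-alkylation of the free 3-OH. The fallback drops protection and capping altogether. It sets out from 2 and 5. The free phenols are condensed biomimetically in 0.1 M aqueous HCl at rt with an excess of 5. The all-trans (4α,6) dimer is then separated from the dominant (4,8) isomers on Sephadex LH-20 followed by preparative HPLC. This comes back to the route directly at 11. The yield is lower, but no new compound is needed.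

**Step 2.** The 7-phenoxide of the flavan-3,4-diol may expel the 4-OH, and the resulting quinone methide would oligomerise. The fallback sets out from 1. The phenols are benzylated while C4 is still a ketone and no leaving group is present (BnBr, K2CO3, acetone, rt), giving 7,3',4'-tri-O-benzylfustin F1. The enantiopurity of F1 is checked by chiral HPLC because dihydroflavonols can ring-open under base. F1 is then reduced with NaBH4 in THF/EtOH, which comes back to the route at 3.

**Step 8.** Nine hydrogenolytic events on one hindered molecule may stall, and the product oxidises easily. The fallback sets out from 10. The bromine is removed first by halogen–lithium exchange (n-BuLi, 3.5 equiv, THF, −78 °C, then MeOH), giving the octa-O-benzyl (4α,6) dimer F2. The benzyl ethers of F2 are then cleaved without reduction, using BCl3 and pentamethylbenzene as cation scavenger in CH2Cl2 at −78 °C. This comes back to the route at 11.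

## Further compounds
F0 | step 6 | none | none
F1 | step 2 | 7,3',4'-tri-O-benzylfustin (2R,3R) | O(Cc1ccccc1)c1ccc2c(c1)O[C@H](c1ccc(OCc3ccccc3)c(OCc3ccccc3)c1)[C@@H](O)C2=O
F2 | step 8 | octa-O-benzyl (4α,6) dimer | O(Cc1ccccc1)c1ccc2c(c1)O[C@H](c1ccc(OCc3ccccc3)c(OCc3ccccc3)c1)[C@@H](O)[C@@H]2c1c(OCc3ccccc3)cc2c(c1OCc3ccccc3)C[C@H](O)[C@@H](c1cc(OCc3ccccc3)c(OCc3ccccc3)c(OCc3ccccc3)c1)O2
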